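Friday's run stopped at 20.0 h with 66% of its electrophile unused and, on paper, 0.0205 M of nucleophile beside it, yet its target was barely creeping up.

| setting | Friday's | Saturday's | flask |
|---|---|---|---|
| electrophile | 0.050 M | 0.050 M | 0.050 M |
| nucleophile | 0.74 equiv | 1.7 equiv | 1.10 equiv |
| free base | 2 equiv | 2 equiv | 2.00 equiv |
| protic impurity | 1 mM | 1 mM | 1.00 mM |
| remark | run made earlier | run made earlier |  |
| time |  |  | 25 h |

| run | time / h | electrophile / % | target / % |
|---|---|---|---|
| Friday's | 4.00 | 87 | 18 |
| Friday's | 8.00 | 78 | 20 |
| Friday's | 12.0 | 74 | 25 |
| Friday's | 15.0 | 73 | 28 |
| Friday's | 20.0 | 66 | 31 |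
| Saturday's | 4.00 | 68 | 34 |
| Saturday's | 8.00 | 52 | 46 |
| Saturday's | 12.0 | 49 | 52 |
| Saturday's | 15.0 | 45 | 55 |
| Saturday's | 20.0 | 40 | 60 |

(standard deviation of a reading: 1.5 percentage points)

- for target the idle adduct is counted in
- what was read earlier has a scatter of 1.5 percentage points, one standard deviation
- on the list of suspects stand: electrophile + nucleophile -> acid set free + target; nucleophile + acid set free <-> protonated nucleophile; acid set free + free base <-> salt of the base; nucleophile + protic impurity -> quenched reagent; nucleophile + target <-> idle adduct
- the earlier runs do not show how much of nucleophile is bound; that part of a forecast is a guess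

- part of the electrophile that has reacted at 25 h
- share of free nucleophile in free nucleophile and protonated nucleophile together, at 25 h

Two people argue over this flask. Both take the protic impurity's share off the charge, which leaves 0.0540 M of nucleophile in the flask and 0.0840 M in Saturday's run.

The first trusts a steady clock, the plain second-order law with one constant k. Saturday's first target reading gives k = 1.39 /M/h. The time constant 1/(k[nucleophile]) at the flask's charge is then 13.3 h, and the flask reaches 66.9%.

The second says k sags, so time is the wrong axis. She inverts the same law at each reading. At 20.0 h Saturday's run gives 14.0 /M and Friday's 13.7 /M, close despite the different charges. Saturday's last interval adds 0.427 /M/h, well below k. Extended to 25 h, that makes 16.1 /M. This is the exposure, the time integral of k a run has collected by then. My own reckoning follows her: the flask reaches 47.3%.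

The forecast takes her side, saying “the nucleophile is being progressively deactivated”. It gives 47% and 60%, and it calls the second figure a guess.

The flask gives 46.7% and 50.0%. The forecast's conversion holds, and its free share is 10 percentage points too high.

    electrophile + nucleophile → acid set free + target (k = 5.38 × 10⁻⁴ /M/s)
    nucleophile + acid set free ⇌ protonated nucleophile, settled at all times (K = 970 /M)
    acid set free + free base ⇌ salt of the base (K = 1.60 × 10⁵ /M, k = 0.00206 /M/s)
    nucleophile + protic impurity → quenched reagent (k = 0.145 /M/s)
    nucleophile + target ⇌ idle adduct, settled at all times (K = 890 /M)

By 2.50 h the protic impurity was down to 0%, and target had reached 17.4%, near the steady clock's 15.9%. That is a nearness of figures, not a steady k, for free nucleophile already stood at 52.3% of its charge. The clock's figure is 1.5 points off there, against 20 points at 25 h. Electrophile kept reacting while free nucleophile fell to 15.1% of its charge at 12.5 h, and at 25.0 h the idle adduct, 0.0195 M, was the nucleophile's resting state, above free nucleophile at 0.00559 M. The conversion reckoned from the exposure 16.1 /M lies 0.60 points above this flask's. At 1.90 equiv of nucleophile it gives 68.7%, and that flask stands at 69.7%.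

The numbers in the tables stem from a simulated flask from invented constants.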